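**Retrosynthetic overview**

- The plan rests on two features of ring C. The O1–C2 bond joins a phenolic oxygen of ring A to the carbon that carries ring B. The C3 hydroxyl with the C4 carbonyl is the enol form of a chromane-3,4-dione.
- Ring C is therefore opened at O1–C2 to an acyclic 1-(2,6-dihydroxyaryl)-3-aryl-3-diazopropane-1,2-dione. Rhodium carbenoid insertion into a phenol O–H bond closes the ring and enolisation gives the flavonol.
- The diazo dione comes from a dihydrochalcone by enolate hydroxylation, ketol oxidation, diazo transfer and desilylation. The dihydrochalcone comes from C-benzylation of the enolate of bis-silylated 2',6'-dihydroxy-4'-methoxyacetophenone with 3-benzyloxy-4-methoxybenzyl bromide.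
- Rings A and B are bought; ring C is the only ring formed (step 9). The cyclisation leaves the 3-OH free, the 5-OH hydrogen-bonded and the 3'-OH benzylated, so sulfation at O3 and hydrogenolysis finish the route.

Key step: step 9

Assumption: the target is taken as the free hydrogen sulfate as drawn; because such monoesters are labile as free acids, the sulfate is carried as its sodium salt and protonated only in the last operation.

**Route**

Step 1
Reactants: 1 1-(2,6-dihydroxy-4-methoxyphenyl)ethan-1-one
Product: 2 1-[2,6-bis(tert-butyldimethylsilyloxy)-4-methoxyphenyl]ethan-1-one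
Conditions: TBSCl (3 equiv), imidazole, DMAP (cat.), DMF, rt to 40 °C
Reagents that add atoms: tert-butyldimethylsilyl chloride, CC(C)(C)[Si](C)(C)Cl
Why: Imidazole-promoted O-silylation of both phenols (Corey conditions) should go to completion with excess reagent despite the hydrogen bond to the ketone, and it avoids the silyl triflate/amine conditions that would also silylate the ketone enol.

Step 2
Reactants: 3 3-(benzyloxy)-4-methoxybenzaldehyde
Product: 4 [3-(benzyloxy)-4-methoxyphenyl]methanol
Conditions: NaBH4, MeOH, 0 °C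
Reagents that add atoms: none
Why: Borohydride reduction of an aromatic aldehyde to the benzylic alcohol, to which the benzyl and methyl ethers are inert.

Step 3
Reactants: 4 [3-(benzyloxy)-4-methoxyphenyl]methanol
Product: 5 2-(benzyloxy)-4-(bromomethyl)-1-methoxybenzene
Conditions: PBr3, Et2O, 0 °C; used at once
Reagents that add atoms: phosphorus tribromide, BrP(Br)Br
Why: Bromide displacement on the phosphite ester of an electron-rich benzylic alcohol is fast at 0 °C, and the bromide is taken on without storage because p-alkoxybenzyl bromides self-alkylate.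

Step 4
Reactants: 2 1-[2,6-bis(tert-butyldimethylsilyloxy)-4-methoxyphenyl]ethan-1-one; 5 2-(benzyloxy)-4-(bromomethyl)-1-methoxybenzene
Product: 7 3-[3-(benzyloxy)-4-methoxyphenyl]-1-[2,6-bis(tert-butyldimethylsilyloxy)-4-methoxyphenyl]propan-1-one, via lithium enolate 6 (not isolated)
Conditions: LDA, THF, −78 °C; then 5, DMPU, −78 to −40 °C
Reagents that add atoms: none
Why: Enolate alkylation (SN2) of the lithium enolate of a methyl ketone with one enolisable position by a reactive benzylic bromide; a slight excess of enolate and temperatures at or below −40 °C should hold back double benzylation and any shift of silicon from an aryl oxygen to the enolate oxygen.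

Step 5
Reactants: 7 3-[3-(benzyloxy)-4-methoxyphenyl]-1-[2,6-bis(tert-butyldimethylsilyloxy)-4-methoxyphenyl]propan-1-one
Product: 9 3-[3-(benzyloxy)-4-methoxyphenyl]-1-[2,6-bis(tert-butyldimethylsilyloxy)-4-methoxyphenyl]-2-hydroxypropan-1-one (racemic), via potassium (Z)-enolate 8 (not isolated)
Conditions: KHMDS, THF, −78 °C; then 3-phenyl-2-(phenylsulfonyl)oxaziridine, −78 °C; then AcOH
Reagents that add atoms: 3-phenyl-2-(phenylsulfonyl)oxaziridine, O=S(=O)(c1ccccc1)N1OC1c1ccccc1
Why: Davis oxidation, in which the enolate carbon attacks the oxaziridine oxygen to give the α-ketol; the new carbinol centre forms as a racemate, which does not matter because step 6 oxidises it.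

Step 6
Reactants: 9 3-[3-(benzyloxy)-4-methoxyphenyl]-1-[2,6-bis(tert-butyldimethylsilyloxy)-4-methoxyphenyl]-2-hydroxypropan-1-one (racemic)
Product: 10 3-[3-(benzyloxy)-4-methoxyphenyl]-1-[2,6-bis(tert-butyldimethylsilyloxy)-4-methoxyphenyl]propane-1,2-dione
Conditions: DMP, CH2Cl2, 0 °C to rt
Reagents that add atoms: none
Why: Dess–Martin oxidation of a secondary α-ketol to the 1,2-dione under near-neutral conditions that spare aryl silyl ethers and the benzyl ether; the product is expected to rest largely as its enol.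

Step 7
Reactants: 10 3-[3-(benzyloxy)-4-methoxyphenyl]-1-[2,6-bis(tert-butyldimethylsilyloxy)-4-methoxyphenyl]propane-1,2-dione
Product: 11 3-[3-(benzyloxy)-4-methoxyphenyl]-1-[2,6-bis(tert-butyldimethylsilyloxy)-4-methoxyphenyl]-3-diazopropane-1,2-dione
Conditions: p-ABSA, Et3N, MeCN, 0 °C to rt, dark
Reagents that add atoms: 4-acetamidobenzenesulfonyl azide, CC(=O)Nc1ccc(cc1)S(=O)(=O)N=[N+]=[N-]
Why: Regitz diazo transfer to the only methylene, which is acidified by the 1,2-dicarbonyl unit and by ring B, so that Et3N suffices and the aryl silyl ethers, which stronger amidine bases can cleave, should survive.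

Step 8
Reactants: 11 3-[3-(benzyloxy)-4-methoxyphenyl]-1-[2,6-bis(tert-butyldimethylsilyloxy)-4-methoxyphenyl]-3-diazopropane-1,2-dione
Product: 12 3-[3-(benzyloxy)-4-methoxyphenyl]-3-diazo-1-(2,6-dihydroxy-4-methoxyphenyl)propane-1,2-dione
Conditions: TBAF, AcOH (slight excess over fluoride), THF, 0 °C, dark; used without storage
Reagents that add atoms: none
Why: Fluoride cleavage of aryl silyl ethers is fast at 0 °C, and the acetic acid buffer protonates each phenoxide as it forms, which should protect the diazo dione from base-induced addition or cleavage while being too weak an acid to protonate the donor–acceptor diazo carbon.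

Step 9
Reactants: 12 3-[3-(benzyloxy)-4-methoxyphenyl]-3-diazo-1-(2,6-dihydroxy-4-methoxyphenyl)propane-1,2-dione
Product: 14 2-[3-(benzyloxy)-4-methoxyphenyl]-3,5-dihydroxy-7-methoxy-4H-chromen-4-one, via chromane-3,4-dione 13 (not isolated)
Conditions: Rh2(OAc)4 (1 mol %), CH2Cl2, 4 Å MS, rt, slow addition of 12 at high dilution
Reagents that add atoms: none
Why: Rh2(OAc)4 takes N2 from the donor–acceptor diazo ketone to give a carbenoid of divalent rhodium at the diazo carbon (the future C2), stabilised by ring B and the adjacent carbonyl; an ortho hydroxyl of ring A adds to this carbon to give an oxonium ylide, and a proton shift releases the catalyst and the chromane-3,4-dione 13, which should enolise at once to the aromatic 3-hydroxy-4-pyranone 14. The closest known reaction type is the Rh2(OAc)4-catalysed intramolecular O–H insertion of α-diazo ketones and esters that carry a tethered phenol or alcohol, which gives oxygen heterocycles. Ring C closes by formation of the O1–C2 bond in a six-membered mode with the rhodium–carbon bond exocyclic to the new ring; the two hydroxyls of ring A are equivalent, so either gives the same ring and the other becomes the 5-OH. No stereocentre survives, since C2 of 13 forms as a racemate and is flattened by enolisation. The step needs O–H insertion to win over Wolff rearrangement, carbenoid dimerisation and intermolecular insertion; the dirhodium tetracarboxylate disfavours the 1,2-acyl shift, the hydroxyl is held where a strain-free six-membered transition state is available, and slow addition keeps the diazo concentration low. If the acidic phenol protonates the diazo carbon before the metal acts, displacement of N2 from the diazonium ion by the same oxygen leads to the same product.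

Step 10
Reactants: 14 2-[3-(benzyloxy)-4-methoxyphenyl]-3,5-dihydroxy-7-methoxy-4H-chromen-4-one
Product: 15 sodium 2-[3-(benzyloxy)-4-methoxyphenyl]-5-hydroxy-7-methoxy-4-oxo-4H-chromen-3-yl sulfate
Conditions: SO3·pyridine, pyridine, rt to 40 °C; then aq. NaHCO3
Reagents that add atoms: sulfur trioxide–pyridine complex, [O-]S(=O)(=O)[n+]1ccccc1; sodium hydrogen carbonate, [Na+].OC(=O)[O-]
Why: O-sulfation of the enolic 3-hydroxyl with an SO3–amine complex; the 5-hydroxyl is locked in a strong hydrogen bond to the C4 carbonyl and should stay free, and the 3'-oxygen is blocked as its benzyl ether.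

Step 11
Reactants: 15 sodium 2-[3-(benzyloxy)-4-methoxyphenyl]-5-hydroxy-7-methoxy-4-oxo-4H-chromen-3-yl sulfate
Product: 17 5-hydroxy-2-(3-hydroxy-4-methoxyphenyl)-7-methoxy-4-oxo-4H-chromen-3-yl hydrogen sulfate (ombuin 3-O-sulfate), via sodium sulfate salt 16 (not isolated)
Conditions: H2 (1 atm), 10% Pd/C, MeOH, rt; filter; then 0.1 M HCl (1.0 equiv), 0 °C, C18 desalting, lyophilise
Reagents that add atoms: none
Why: Hydrogenolysis of the benzyl ether over Pd/C should leave the sulfate monoester and the C2–C3 double bond of the pyranone untouched, and one equivalent of cold dilute acid then converts the sodium salt into the hydrogen sulfate.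

**Compound list**

1 | 1-(2,6-dihydroxy-4-methoxyphenyl)ethan-1-one (2',6'-dihydroxy-4'-methoxyacetophenone) | COc1cc(O)c(C(C)=O)c(O)c1 | starting material
2 | 1-[2,6-bis(tert-butyldimethylsilyloxy)-4-methoxyphenyl]ethan-1-one | COc1cc(O[Si](C)(C)C(C)(C)C)c(C(C)=O)c(O[Si](C)(C)C(C)(C)C)c1 | intermediate
3 | 3-(benzyloxy)-4-methoxybenzaldehyde | COc1ccc(C=O)cc1OCc1ccccc1 | starting material
4 | [3-(benzyloxy)-4-methoxyphenyl]methanol | COc1ccc(CO)cc1OCc1ccccc1 | intermediate
5 | 2-(benzyloxy)-4-(bromomethyl)-1-methoxybenzene | COc1ccc(CBr)cc1OCc1ccccc1 | intermediate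
6 | lithium 1-[2,6-bis(tert-butyldimethylsilyloxy)-4-methoxyphenyl]ethen-1-olate (not isolated) | [Li+].[O-]C(=C)c1c(O[Si](C)(C)C(C)(C)C)cc(OC)cc1O[Si](C)(C)C(C)(C)C | intermediate
7 | 3-[3-(benzyloxy)-4-methoxyphenyl]-1-[2,6-bis(tert-butyldimethylsilyloxy)-4-methoxyphenyl]propan-1-one | COc1cc(O[Si](C)(C)C(C)(C)C)c(C(=O)CCc2ccc(OC)c(OCc3ccccc3)c2)c(O[Si](C)(C)C(C)(C)C)c1 | intermediate
8 | potassium (Z)-3-[3-(benzyloxy)-4-methoxyphenyl]-1-[2,6-bis(tert-butyldimethylsilyloxy)-4-methoxyphenyl]prop-1-en-1-olate (not isolated) | [K+].[O-]/C(=C\Cc1ccc(OC)c(OCc2ccccc2)c1)c1c(O[Si](C)(C)C(C)(C)C)cc(OC)cc1O[Si](C)(C)C(C)(C)C | intermediate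
9 | 3-[3-(benzyloxy)-4-methoxyphenyl]-1-[2,6-bis(tert-butyldimethylsilyloxy)-4-methoxyphenyl]-2-hydroxypropan-1-one (racemic) | COc1cc(O[Si](C)(C)C(C)(C)C)c(C(=O)C(O)Cc2ccc(OC)c(OCc3ccccc3)c2)c(O[Si](C)(C)C(C)(C)C)c1 | intermediate
10 | 3-[3-(benzyloxy)-4-methoxyphenyl]-1-[2,6-bis(tert-butyldimethylsilyloxy)-4-methoxyphenyl]propane-1,2-dione | COc1cc(O[Si](C)(C)C(C)(C)C)c(C(=O)C(=O)Cc2ccc(OC)c(OCc3ccccc3)c2)c(O[Si](C)(C)C(C)(C)C)c1 | intermediate
11 | 3-[3-(benzyloxy)-4-methoxyphenyl]-1-[2,6-bis(tert-butyldimethylsilyloxy)-4-methoxyphenyl]-3-diazopropane-1,2-dione | COc1cc(O[Si](C)(C)C(C)(C)C)c(C(=O)C(=O)C(=[N+]=[N-])c2ccc(OC)c(OCc3ccccc3)c2)c(O[Si](C)(C)C(C)(C)C)c1 | intermediate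
12 | 3-[3-(benzyloxy)-4-methoxyphenyl]-3-diazo-1-(2,6-dihydroxy-4-methoxyphenyl)propane-1,2-dione | COc1cc(O)c(C(=O)C(=O)C(=[N+]=[N-])c2ccc(OC)c(OCc3ccccc3)c2)c(O)c1 | intermediate
13 | 2-[3-(benzyloxy)-4-methoxyphenyl]-5-hydroxy-7-methoxy-2H-chromene-3,4-dione (racemic at C2, not isolated) | COc1cc(O)c2C(=O)C(=O)C(c3ccc(OC)c(OCc4ccccc4)c3)Oc2c1 | intermediate
14 | 2-[3-(benzyloxy)-4-methoxyphenyl]-3,5-dihydroxy-7-methoxy-4H-chromen-4-one | COc1cc(O)c2c(=O)c(O)c(-c3ccc(OC)c(OCc4ccccc4)c3)oc2c1 | intermediate
15 | sodium 2-[3-(benzyloxy)-4-methoxyphenyl]-5-hydroxy-7-methoxy-4-oxo-4H-chromen-3-yl sulfate | COc1cc(O)c2c(=O)c(OS(=O)(=O)[O-])c(-c3ccc(OC)c(OCc4ccccc4)c3)oc2c1.[Na+] | intermediate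
16 | sodium 5-hydroxy-2-(3-hydroxy-4-methoxyphenyl)-7-methoxy-4-oxo-4H-chromen-3-yl sulfate (not isolated) | COc1cc(O)c2c(=O)c(OS(=O)(=O)[O-])c(-c3ccc(OC)c(O)c3)oc2c1.[Na+] | intermediate
17 | 5-hydroxy-2-(3-hydroxy-4-methoxyphenyl)-7-methoxy-4-oxo-4H-chromen-3-yl hydrogen sulfate (ombuin 3-O-sulfate) | COc1cc(O)c2c(=O)c(OS(=O)(=O)O)c(-c3ccc(OC)c(O)c3)oc2c1 | target

**Step count**

Total: 11 steps. Longest linear sequence: 10 steps (from 3: steps 2 to 11).

**Steps most likely to fail**

1. Step 9 (carbenoid O–H insertion). What may go wrong: loss of N2 followed by 1,2-acyl shift (Wolff rearrangement) and trapping of the ketene by the phenol; reversible addition of the ortho phenol to the neighbouring carbonyl before the carbenoid forms, so that the carbenoid rearranges instead of inserting; carbenoid dimerisation or intermolecular insertion.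
 Fallback (ring C closed by epoxide opening instead of carbene insertion), setting out from 1 and 3 and returning at 14. Compound 1 is converted with MOMCl and NaH in DMF into 1-[4-methoxy-2,6-bis(methoxymethoxy)phenyl]ethan-1-one F1. Claisen–Schmidt condensation of F1 with 3 (KOH, EtOH) should give (E)-3-[3-(benzyloxy)-4-methoxyphenyl]-1-[4-methoxy-2,6-bis(methoxymethoxy)phenyl]prop-2-en-1-one F2. Alkaline H2O2 (NaOH, MeOH–THF) should give the racemic trans-epoxide [3-[3-(benzyloxy)-4-methoxyphenyl]oxiran-2-yl][4-methoxy-2,6-bis(methoxymethoxy)phenyl]methanone F3. HCl in MeOH at 50 °C removes both acetals, and the freed phenol opens the epoxide at the benzylic carbon to give racemic trans-2-[3-(benzyloxy)-4-methoxyphenyl]-3,5-dihydroxy-7-methoxychroman-4-one F4. Dehydrogenation with I2 and KOAc in AcOH then gives 14. Protecting the 2'-oxygen through the epoxidation avoids the aurone formation that 6'-oxygenated 2'-hydroxychalcones show under direct oxidative cyclisation.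

2. Step 8 (unmasking the two phenols beside the diazo dione). What may go wrong: addition of a fluoride-generated phenoxide to the adjacent carbonyl, cleavage of the C1–C2 bond, or loss of nitrogen before the catalyst is present.
 Fallback (silyl groups removed before the diazo group exists), setting out from 10 and returning at 12. Compound 10 is desilylated with TBAF and AcOH in THF to 3-[3-(benzyloxy)-4-methoxyphenyl]-1-(2,6-dihydroxy-4-methoxyphenyl)propane-1,2-dione F5, which is expected to rest partly as its cyclic hemiketal. Regitz diazo transfer (p-ABSA, Et3N, MeCN, 0 °C) on the ring-opened enolate then gives 12 directly, so the diazo compound never meets fluoride.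

3. Step 4 (enolate benzylation). What may go wrong: proton exchange between enolate and product leading to double benzylation, and migration of a silyl group from an aryl oxygen to the enolate oxygen on warming.
 Fallback (aldol condensation and conjugate reduction instead of alkylation), setting out from 2 and 3 and returning at 7. The lithium enolate 6 (LDA, THF, −78 °C) is added to aldehyde 3 at −78 °C, where addition is much faster than alkylation, to give racemic 3-[3-(benzyloxy)-4-methoxyphenyl]-1-[2,6-bis(tert-butyldimethylsilyloxy)-4-methoxyphenyl]-3-hydroxypropan-1-one F6. Dehydration with catalytic p-TsOH in toluene at 60 °C should give (E)-3-[3-(benzyloxy)-4-methoxyphenyl]-1-[2,6-bis(tert-butyldimethylsilyloxy)-4-methoxyphenyl]prop-2-en-1-one F7. Hydrogenation of the enone double bond with H2 over RhCl(PPh3)3 in benzene, which leaves the benzyl ether and the ketone alone, gives 7. This fallback also removes steps 2 and 3.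

**Further compounds**

F1 | step 9 | 1-[4-methoxy-2,6-bis(methoxymethoxy)phenyl]ethan-1-one | COCOc1cc(OC)cc(OCOC)c1C(C)=O
F2 | step 9 | (E)-3-[3-(benzyloxy)-4-methoxyphenyl]-1-[4-methoxy-2,6-bis(methoxymethoxy)phenyl]prop-2-en-1-one | COCOc1cc(OC)cc(OCOC)c1C(=O)/C=C/c1ccc(OC)c(OCc2ccccc2)c1
F3 | step 9 | trans-[3-[3-(benzyloxy)-4-methoxyphenyl]oxiran-2-yl][4-methoxy-2,6-bis(methoxymethoxy)phenyl]methanone (racemic, one enantiomer drawn) | COCOc1cc(OC)cc(OCOC)c1C(=O)[C@@H]1O[C@H]1c1ccc(OC)c(OCc2ccccc2)c1
F4 | step 9 | trans-2-[3-(benzyloxy)-4-methoxyphenyl]-3,5-dihydroxy-7-methoxychroman-4-one (racemic, 2R,3R enantiomer drawn) | COc1cc(O)c2C(=O)[C@H](O)[C@@H](c3ccc(OC)c(OCc4ccccc4)c3)Oc2c1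
F5 | step 8 | 3-[3-(benzyloxy)-4-methoxyphenyl]-1-(2,6-dihydroxy-4-methoxyphenyl)propane-1,2-dione | COc1cc(O)c(C(=O)C(=O)Cc2ccc(OC)c(OCc3ccccc3)c2)c(O)c1
F6 | step 4 | 3-[3-(benzyloxy)-4-methoxyphenyl]-1-[2,6-bis(tert-butyldimethylsilyloxy)-4-methoxyphenyl]-3-hydroxypropan-1-one (racemic) | COc1cc(O[Si](C)(C)C(C)(C)C)c(C(=O)CC(O)c2ccc(OC)c(OCc3ccccc3)c2)c(O[Si](C)(C)C(C)(C)C)c1
F7 | step 4 | (E)-3-[3-(benzyloxy)-4-methoxyphenyl]-1-[2,6-bis(tert-butyldimethylsilyloxy)-4-methoxyphenyl]prop-2-en-1-one | COc1cc(O[Si](C)(C)C(C)(C)C)c(C(=O)/C=C/c2ccc(OC)c(OCc3ccccc3)c2)c(O[Si](C)(C)C(C)(C)C)c1
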